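Remark on the chemistry: the target SMILES encodes a centrosymmetric (meso, achiral) molecule, so all chiral intermediates are carried as racemates and their SMILES show one enantiomer. Steps 1 to 5 act on both benzylic arms of a symmetric arene, so each consumes two equivalents of its reagent per molecule of substrate. Atom labels C1–O26 follow the order of the target SMILES.

## Analysis of the target

The target is a pentacyclic cage built on a central cyclohexane-1,4-dione (C7, C8, C10, C14, C25, C23; ketones at C8 and C25). The enone unit C12(=O)–C2(Me)=C3 bridges C10 and C7 (carbocycle A) and the enone unit C21(=O)–C19(Me)=C18 bridges C23 and C14 (carbocycle B), so each half is a bicyclo[3.3.1]non-3-ene-2,9-dione. Two oxolanes (C3–C4–O5–C6–C7 and C18–C17–O16–C15–C14) are fused at the C3–C7 and C18–C14 bonds. The four stereocentres are the quaternary carbons C7 and C14 and the tertiary carbinols C10 and C23; the two bridges lie on opposite faces of the central ring and the halves are related by a centre of inversion. The fragile groups are the two bridgehead α-hydroxy-β-diketones (retro-Claisen cleavage, α-ketol shift) and the non-enolisable β-diketones in general, which alkoxide or hydroxide cleave. The difficulty is that all six carbons of the central ring are fully substituted, with two pairs of adjacent fully substituted centres (C7/C23 and C10/C14). The strategy rests on three observations: C8 and C25 are para, as in a hydroquinone whose benzylic carbons are C6 and C15; C10–C12 is the bond an acyl radical at C12 makes with the β-carbon of the ene-dione C10=C14–C25=O; and C14–C18 is the bond the resulting α-keto radical makes with a tethered alkene carbon that carries a radical leaving group.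

## Retrosynthetic reasoning

17 to 16: the C10–O and C23–O bonds are cut first because the α-hydroxy-β-diketones are the most fragile groups. In 16 both carbons are bridgehead C–H flanked by two carbonyls, so oxygen can only enter with retention; the forward step is a double enolate hydroxylation.

16 to 14 via 15: the C21–C23 bond is cut after lowering C21 to the carbinol. This opens ring B to 14, which carries a C21 aldehyde on the exocyclic C18=C19 alkene, cis to C14, and has C23 as its only enolisable carbon. Forward, an aldol addition and one oxidation close ring B.

14 to 13 (key disconnection): the C10–C12 and C14–C18 bonds are cut together. This removes ring A and the second oxolane and leaves a spiro cyclohexene-1,4-dione, a dearomatised hydroquinone. Forward, C12 is a formyl carbon, C10=C14 the only alkene in its reach and C18 carries an ethylsulfanyl group, so one thiyl-carried radical chain should build two rings, two bonds and the C10 and C14 stereocentres.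

13 to 11: the C7–C3 bond is cut, which returns an aromatic hydroquinone with two ether arms. Forward, the monophenolate attacks its own arm through the ortho carbon C7 and expels a leaving group from C3. The arms must differ. Bromide sits on the arm that closes ionically (irreversible, no thiolate released). The ethylsulfanyl group sits on the arm kept for the radical step; as a push–pull alkene that arm is also the poorer electrophile, so the phenolate next to it should not close. Free thiolate must not meet 13: it would add to C10 and eject the C15 ether, or add to C3 and let C7–C3 cleave with rearomatisation.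

11 to 7 and 8: the hydroquinone is masked as its dimethyl ether 9, and the two arms of 9 are differentiated by exchanging one vinylic bromide of the symmetric bis-bromide 7 for the sulfur of 8.

7 to 3 via 6, 5 and 4: each tetrasubstituted β-bromo enal comes from a β-keto ester. The ketone carbon becomes C3–Br, enolate alkylation puts the methyl on C2, and the ester is reduced and re-oxidised to the formyl group. The 1,3-dicarbonyl fixes the regiochemistry without an alkyne carbometalation, which would place a metal β to the ether oxygen.

3 to 1 and 2: the C4–O5 and C17–O16 ether bonds are cut. Forward, each of the two benzylic alkoxides of 1 displaces the chloride of one molecule of 2, so two molecules of 2 are taken up per molecule of 1.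

## Alternatives that were turned down

Alternative 1: The last skeletal bonds made would be C7–C6 and C14–C15. The finished carbocyclic cage A2 (vinylogous methyl esters at C3 and C18, silyl ethers at C10 and C23) would be metalated at both bridgeheads with a hindered lithium amide and alkylated with the chloromethyl ether A3 to give A1. In its favour, bridgehead metalation and alkylation of bicyclo[3.3.1]nonane diones is the best-precedented reaction type in this problem, retention is automatic, and the C10 and C23 oxygens are already present. On that point it is stronger, because it avoids the late bridgehead hydroxylation of step 12. Against it, the step closes no ring and moves the real difficulty into A2, for which no short access is apparent. Each alkylation must also create a quaternary carbon next to a fully substituted silyloxy carbon, which is sterically poor for SN2 attack by a pyramidal bridgehead anion. A1 still lacks C4 and C17, so both methoxy groups must later be exchanged for carbon and two ethers closed. The chosen strategy gives up that precedent; in exchange, C4, C17 and both ether oxygens come in with the starting materials, and one step builds ring A, an oxolane and the C10 and C14 centres.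

Alternative 2: The cuts are C7–C3, C10–C12 and O5–C6 and their counterparts C14–C18, C23–C21 and O16–C15, all made in one operation from the bis(hydroxymethylene) dione A5 and two molecules of the bromobutenolide A6. Each formyl-activated carbon would displace bromide by addition–elimination, the neighbouring ketone enolate would open the lactone by Claisen acylation, and the freed alkoxide would close on the formyl carbon to give the bis-lactol A4. In its favour, it is the shortest and most convergent plan, it uses the symmetry of the target, and every bond is made with matched two-electron polarity. On step economy and on the reliability of the first C–C bond it is stronger than the chosen route. Against it, the Claisen step must form a β-diketone whose central carbon is a bridgehead and cannot be deprotonated to pull the equilibrium, in a medium containing alkoxide, which cleaves exactly such diketones and deformylates the quaternary α-formyl ketone. The second annulation must also occur anti to the first on an already congested bicycle. A4 then needs two lactol deoxygenations next to ketones and enones, plus the same bridgehead hydroxylations. The chosen strategy offers instead a C10–C12 bond made under neutral radical conditions, where the retro-Claisen channel is closed, and oxolanes formed directly at the ether oxidation level.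

Alternative 3: The same four carbon–carbon bonds (C7–C3, C10–C12, C14–C18, C23–C21) would be made by two successive Effenberger-type annulations of the bis(enol ether) A8 with methylmalonyl dichloride A9, giving the doubly bridged hexaketone A7. In its favour, this annulation is the classical entry to bicyclo[3.3.1]nonane triones, one reagent brings the methyl group and both bridge carbonyls, and two uses of one reaction deliver both carbocycles. In precedent for the ring-forming event it is stronger than the chosen key step. Against it, the reaction is inefficient even once, and the second annulation must run on an already bridged, deactivated enol ether and on the face opposite the first bridge. A8 requires dissolving-metal reduction of an arene with two benzylic ethers, which such conditions cleave. A7 has oxygen, not carbon, at C3 and C18, so C4 and C17 must still be added (regioselective activation of C3–O over C12–O, cross-coupling, two ether closures) before the same hydroxylations. The chosen strategy is less precedented in its key step but needs no later one-carbon homologation; only an aldol closure, one oxidation and the hydroxylation remain.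

Key step: step 9

## Route

Step 1
Reactants: 1 (2,5-dimethoxy-1,4-phenylene)dimethanol; 2 ethyl 4-chloro-3-oxobutanoate (two molecules, one for each benzylic alcohol)
Product: 3 diethyl 4,4'-[(2,5-dimethoxy-1,4-phenylene)bis(methyleneoxy)]bis(3-oxobutanoate)
Conditions: 2 (2.2 equiv), NaH (4.6 equiv), THF, 0 °C → rt
Reagents that add atoms: ethyl 4-chloro-3-oxobutanoate (second molecule of 2), CCOC(=O)CC(=O)CCl
Why: Twofold Williamson-type etherification, each benzylic oxygen of 1 taking up one molecule of 2; one equivalent of NaH per molecule of 2 turns it into its sodium enolate, which protects the β-keto ester, and each benzylic alkoxide displaces the primary chloride next to the ketone, the standard route to 4-alkoxyacetoacetates.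

Step 2
Reactants: 3 diethyl 4,4'-[(2,5-dimethoxy-1,4-phenylene)bis(methyleneoxy)]bis(3-oxobutanoate)
Product: 4 diethyl 4,4'-[(2,5-dimethoxy-1,4-phenylene)bis(methyleneoxy)]bis(2-methyl-3-oxobutanoate) (diastereomer mixture)
Conditions: MeI (2.1 equiv), K2CO3, acetone, rt → 40 °C
Reagents that add atoms: iodomethane, CI
Why: Acetoacetic ester alkylation on both arms; carbonate deprotonates only the carbon between the two carbonyls (future C2 and C19), and one equivalent of iodomethane per site limits double methylation. The new stereocentres are labile and vanish in step 3.

Step 3
Reactants: 4 diethyl 4,4'-[(2,5-dimethoxy-1,4-phenylene)bis(methyleneoxy)]bis(2-methyl-3-oxobutanoate)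
Product: 5 diethyl 4,4'-[(2,5-dimethoxy-1,4-phenylene)bis(methyleneoxy)]bis(3-bromo-2-methylbut-2-enoate) (E/Z mixture at both alkenes)
Conditions: Ph3PBr2 (2.4 equiv), Et3N, MeCN, 0 °C → rt
Reagents that add atoms: dibromotriphenylphosphorane, BrP(Br)(c1ccccc1)(c1ccccc1)c1ccccc1
Why: Deoxybromination of the enol of a β-keto ester (vinylogous acid bromide formation) on both arms; the amine buffer protects the acid-labile dimethoxybenzyl ethers. The E/Z mixture is acceptable because both alkene geometries are erased in steps 8 and 9.

Step 4
Reactants: 5 diethyl 4,4'-[(2,5-dimethoxy-1,4-phenylene)bis(methyleneoxy)]bis(3-bromo-2-methylbut-2-enoate)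
Product: 6 4,4'-[(2,5-dimethoxy-1,4-phenylene)bis(methyleneoxy)]bis(3-bromo-2-methylbut-2-en-1-ol) (E/Z mixture)
Conditions: i-Bu2AlH (5 equiv), CH2Cl2, −78 °C; aq. KNaC4H4O6 work-up
Reagents that add atoms: none
Why: 1,2-Reduction of both enoates to allylic alcohols with i-Bu2AlH at low temperature; the vinyl bromides and benzylic ethers are inert.

Step 5
Reactants: 6 4,4'-[(2,5-dimethoxy-1,4-phenylene)bis(methyleneoxy)]bis(3-bromo-2-methylbut-2-en-1-ol)
Product: 7 4,4'-[(2,5-dimethoxy-1,4-phenylene)bis(methyleneoxy)]bis(3-bromo-2-methylbut-2-enal) (E/Z mixture)
Conditions: MnO2, CH2Cl2, rt
Reagents that add atoms: none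
Why: MnO2 oxidation of allylic alcohols; it is selective for the allylic carbinols and leaves the electron-rich arene and the vinyl bromides untouched.

Step 6
Reactants: 7 4,4'-[(2,5-dimethoxy-1,4-phenylene)bis(methyleneoxy)]bis(3-bromo-2-methylbut-2-enal); 8 ethanethiol
Product: 9 3-bromo-4-{[4-({[2-(ethylsulfanyl)-3-methyl-4-oxobut-2-en-1-yl]oxy}methyl)-2,5-dimethoxyphenyl]methoxy}-2-methylbut-2-enal (E/Z mixture)
Conditions: 8 (0.7 equiv), Et3N, CH2Cl2, −40 °C; unreacted 7 recycled
Reagents that add atoms: none
Why: Nucleophilic vinylic substitution (addition–elimination) of the vinylogous acyl bromide by thiolate; the two arms are equivalent and independent, so a sub-stoichiometric charge of 8 should give a statistical mixture from which 9 is separated and 7 returned. Sulfur is introduced here, before dearomatisation, because free thiolate is not compatible with the ene-dione of 13.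

Step 7
Reactants: 9 3-bromo-4-{[4-({[2-(ethylsulfanyl)-3-methyl-4-oxobut-2-en-1-yl]oxy}methyl)-2,5-dimethoxyphenyl]methoxy}-2-methylbut-2-enal
Product: 11 2-{[(2-bromo-3-methyl-4-oxobut-2-en-1-yl)oxy]methyl}-5-({[2-(ethylsulfanyl)-3-methyl-4-oxobut-2-en-1-yl]oxy}methyl)benzene-1,4-diol, via quinone 10 (not isolated)
Conditions: (NH4)2Ce(NO3)6 (2.5 equiv), MeCN–H2O, 0 °C; then L-ascorbic acid, EtOAc–H2O, rt, under Ar
Reagents that add atoms: water, O
Why: Oxidative demethylation of the 1,4-dimethoxyarene by tetravalent cerium (water supplies the quinone oxygens) followed by reduction of quinone 10 with ascorbic acid; the arene is oxidised well before the acceptor-substituted sulfide or the enals.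

Step 8
Reactants: 11 2-{[(2-bromo-3-methyl-4-oxobut-2-en-1-yl)oxy]methyl}-5-({[2-(ethylsulfanyl)-3-methyl-4-oxobut-2-en-1-yl]oxy}methyl)benzene-1,4-diol
Product: 13 racemic (E)-2-[8-({[2-(ethylsulfanyl)-3-methyl-4-oxobut-2-en-1-yl]oxy}methyl)-6,9-dioxo-2-oxaspiro[4.5]dec-7-en-4-ylidene]propanal, via spiro dienol 12 (not isolated)
Conditions: LiOt-Bu (1.0 equiv), PhMe–THF (9:1), −20 °C → rt, 5 mM, Ar
Reagents that add atoms: none
Why: Proposed new method: the lithium monophenolate at the C8 oxygen attacks C3 of its own β-bromo enal through the ortho carbon C7 (5-exo-trig, enolate double bond exocyclic to the new ring), bromide leaves irreversibly, and the 4-hydroxycyclohexa-2,4-dienone 12 tautomerises to the ene-dione, which cannot rearomatise because C7 is quaternary; attack through oxygen would need a seven-membered ring and is further disfavoured by the lithium counter-ion in a non-polar medium, and the phenolate at the C25 oxygen should leave its own arm alone because the ethylsulfanyl enal is a push–pull alkene that is far less electrophilic and carries a poorer leaving group. The closest known types are ortho C-alkylation of phenolates at a substituted carbon with loss of aromaticity (alkylative dearomatisation) and nucleophilic vinylic substitution of β-halo enals by enolates; their combination on a hydroquinone monophenolate is not known. C7 is the only stereocentre (racemic), and the E enal (formyl cis to C7) is expected as the less strained isomer, any Z isomer being equilibrated under the radical conditions of step 9.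

Step 9
Reactants: 13 racemic (E)-2-[8-({[2-(ethylsulfanyl)-3-methyl-4-oxobut-2-en-1-yl]oxy}methyl)-6,9-dioxo-2-oxaspiro[4.5]dec-7-en-4-ylidene]propanal
Product: 14 racemic ring-A-closed bis-oxolane enal (bicyclo[3.3.1]nonene trione; C12 on C10 cis to C3 on C7; C18 on C14 anti to that bridge; E enal with formyl cis to C14)
Conditions: t-C12H25SH (0.1 equiv), AIBN (0.2 equiv, in portions), PhH, 80 °C, 5 mM, slow Ar sweep to remove EtSH
Reagents that add atoms: none
Why: Proposed new method: a thiyl radical (first from the catalytic tertiary thiol, then the ethylthiyl radical released by the substrate) reversibly abstracts the formyl hydrogen at C12 (polarity-reversal catalysis), while the C21 acyl radical of the tether has no alkene in reach and returns to the aldehyde. The nucleophilic C12 acyl radical adds 6-exo-trig to C10, the β-carbon of the C25 enone, closing ring A and leaving a tertiary α-keto radical at C14. That radical adds 5-exo-trig to C18, the sulfur-bearing carbon of the tether, and the α-formyl radical at C19 expels the ethylthiyl radical by β-scission, which closes the second oxolane, restores C18=C19 and carries the chain. The closest known types are thiol-catalysed radical-chain hydroacylation of electron-poor alkenes, acyl-radical 6-exo cyclisation onto enones and radical vinylation by addition–β-elimination on β-sulfanyl or β-stannyl acrylates; their union in one chain and the ipso attack of an α-keto radical on a β-sulfanyl enal are not known. C10 is set by the tether: C12 is held on the face of C7 that carries C3, so the new ring can only be cis-bridged. C14 is set by the new bridge: C12 and C2 lie under the central ring, so C18 bonds to the opposite lobe of the planar C14 radical and C15 swings to the bridge side, which is the anti arrangement of the target. The step needs acyl addition at C10 only and 5-exo closure at C18 rather than 6-endo at C19; C10=C14 is the only alkene within reach of C12, attack at C18 gives the formyl-stabilised radical that can fragment, and premature hydrogen transfer to C14 is held down by catalytic thiol, high dilution and removal of EtSH. The E enal (formyl cis to the quaternary C14) is the less strained isomer and is reachable by reversible thiyl addition–elimination.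

Step 10
Reactants: 14 racemic ring-A-closed bis-oxolane enal
Product: 15 racemic cage carbinol (10,23-dideoxy cage with secondary hydroxyl at C21; C21 epimers)
Conditions: DBU (0.2 equiv), CH2Cl2, 0 °C → rt
Reagents that add atoms: none
Why: Intramolecular aldol addition; C23 is the only enolisable position next to C25 (C14 is quaternary, the C10 bridgehead does not enolise under amine base) and its enolate reaches the C21 aldehyde only on the face that carries C18, which fixes C23, while the C21 carbinol mixture is removed in step 11. Dehydration would need a bridgehead alkene and does not occur; alkoxide and hydroxide are avoided because they would cleave the non-enolisable C8/C12 β-diketone.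

Step 11
Reactants: 15 racemic cage carbinol
Product: 16 10,23-dideoxy target (centrosymmetric tetraketone with bridgehead hydrogens at C10 and C23)
Conditions: Dess–Martin periodinane (1.5 equiv), CH2Cl2, rt
Reagents that add atoms: none
Why: Dess–Martin oxidation of the secondary allylic alcohol to the ring-B enone under neutral conditions, which avoids retro-aldol and retro-Claisen pathways.

Step 12
Reactants: 16 10,23-dideoxy target
Product: 17 CNP0299498.2 (target)
Conditions: KN(SiMe3)2 (2.4 equiv), THF, −78 °C; then 2-(benzenesulfonyl)-3-phenyloxaziridine (3 equiv), −78 °C; AcOH quench at −78 °C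
Reagents that add atoms: 2-(benzenesulfonyl)-3-phenyloxaziridine, O=S(=O)(c1ccccc1)N1OC1c1ccccc1
Why: Enolate hydroxylation with an N-sulfonyloxaziridine (Davis oxidation) at both bridgeheads; each bridgehead C–H lies between two carbonyls and the bicyclo[3.3.1]nonane frame tolerates a bridgehead enolate, as used in bridgehead substitutions of related diones, and the non-nucleophilic silazide cannot trigger retro-Claisen cleavage. Oxygen can only arrive with retention at a bridgehead, so C10 and C23 are fixed by the cage.

## Compound list

1 | (2,5-dimethoxy-1,4-phenylene)dimethanol | COc1cc(CO)c(OC)cc1CO | starting material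
2 | ethyl 4-chloro-3-oxobutanoate | CCOC(=O)CC(=O)CCl | starting material
3 | diethyl 4,4'-[(2,5-dimethoxy-1,4-phenylene)bis(methyleneoxy)]bis(3-oxobutanoate) | CCOC(=O)CC(=O)COCc1cc(OC)c(COCC(=O)CC(=O)OCC)cc1OC | intermediate
4 | diethyl 4,4'-[(2,5-dimethoxy-1,4-phenylene)bis(methyleneoxy)]bis(2-methyl-3-oxobutanoate), diastereomer mixture | CCOC(=O)C(C)C(=O)COCc1cc(OC)c(COCC(=O)C(C)C(=O)OCC)cc1OC | intermediate
5 | diethyl 4,4'-[(2,5-dimethoxy-1,4-phenylene)bis(methyleneoxy)]bis(3-bromo-2-methylbut-2-enoate), E/Z mixture | CCOC(=O)C(C)=C(Br)COCc1cc(OC)c(COCC(Br)=C(C)C(=O)OCC)cc1OC | intermediate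
6 | 4,4'-[(2,5-dimethoxy-1,4-phenylene)bis(methyleneoxy)]bis(3-bromo-2-methylbut-2-en-1-ol), E/Z mixture | OCC(C)=C(Br)COCc1cc(OC)c(COCC(Br)=C(C)CO)cc1OC | intermediate
7 | 4,4'-[(2,5-dimethoxy-1,4-phenylene)bis(methyleneoxy)]bis(3-bromo-2-methylbut-2-enal), E/Z mixture | O=CC(C)=C(Br)COCc1cc(OC)c(COCC(Br)=C(C)C=O)cc1OC | intermediate
8 | ethanethiol | CCS | starting material
9 | 3-bromo-4-{[4-({[2-(ethylsulfanyl)-3-methyl-4-oxobut-2-en-1-yl]oxy}methyl)-2,5-dimethoxyphenyl]methoxy}-2-methylbut-2-enal, E/Z mixture | O=CC(C)=C(SCC)COCc1cc(OC)c(COCC(Br)=C(C)C=O)cc1OC | intermediate
10 | 2-{[(2-bromo-3-methyl-4-oxobut-2-en-1-yl)oxy]methyl}-5-({[2-(ethylsulfanyl)-3-methyl-4-oxobut-2-en-1-yl]oxy}methyl)cyclohexa-2,5-diene-1,4-dione | O=CC(C)=C(SCC)COCC1=CC(=O)C(COCC(Br)=C(C)C=O)=CC1=O | intermediate (not isolated)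
11 | 2-{[(2-bromo-3-methyl-4-oxobut-2-en-1-yl)oxy]methyl}-5-({[2-(ethylsulfanyl)-3-methyl-4-oxobut-2-en-1-yl]oxy}methyl)benzene-1,4-diol | O=CC(C)=C(SCC)COCc1cc(O)c(COCC(Br)=C(C)C=O)cc1O | intermediate
12 | racemic (E)-2-[8-({[2-(ethylsulfanyl)-3-methyl-4-oxobut-2-en-1-yl]oxy}methyl)-9-hydroxy-6-oxo-2-oxaspiro[4.5]deca-7,9-dien-4-ylidene]propanal | O=C/C(C)=C1/COC[C@]12C(=O)C=C(COCC(SCC)=C(C)C=O)C(O)=C2 | intermediate (not isolated)
13 | racemic (E)-2-[8-({[2-(ethylsulfanyl)-3-methyl-4-oxobut-2-en-1-yl]oxy}methyl)-6,9-dioxo-2-oxaspiro[4.5]dec-7-en-4-ylidene]propanal; tether alkene E/Z mixture | O=C/C(C)=C1/COC[C@]12C(=O)C=C(COCC(SCC)=C(C)C=O)C(=O)C2 | intermediate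
14 | racemic ring-A-closed bis-oxolane enal; relative configuration at C7, C10, C14 as in the target; E enal | CC1=C4[C@]3(COC4)C(=O)[C@H](C1=O)[C@]5(COC/C5=C(C)/C=O)C(=O)C3 | intermediate
15 | racemic cage carbinol (hydrogen at C10 and C23, hydroxyl at C21, C21 epimers) | CC1=C2COC[C@]23C(=O)[C@H](C1=O)[C@@]12COCC1=C(C)C(O)[C@@H]3C2=O | intermediate
16 | 10,23-dideoxy target (meso tetraketone) | CC1=C2COC[C@]23C(=O)[C@H](C1=O)[C@@]12COCC1=C(C)C(=O)[C@@H]3C2=O | intermediate
17 | CNP0299498.2 | CC1=C2COC[C@]23C(=O)[C@](O)(C1=O)[C@@]12COCC1=C(C)C(=O)[C@]3(O)C2=O | target

## Step count and least certain steps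

Total steps: 12. Longest linear sequence: 12 (from 1).

Step 9 (key step, proposed new method). The most likely failure is premature hydrogen transfer to the C14 radical before it attacks the fully substituted C18, which would stop the cascade after ring A. Closure at C19 (6-endo) is also possible, since polarity favours an electrophilic α-keto radical attacking the α-carbon of the push–pull alkene. Further leaks are conjugate addition of the liberated thiol to the ene-dione and hydrogen abstraction at the allylic ether methylenes. The fallback uses known two-electron chemistry and sets out from 13. A thiazolium-carbene catalyst (3-benzyl-5-(2-hydroxyethyl)-4-methylthiazolium chloride, Et3N, dioxane, 70 °C) should effect an intramolecular Stetter addition of the C12 aldehyde to C10; only this aldehyde has an acceptor in reach. This gives the ring-A-closed diketone with hydrogen at C14 and the open tether, F1. DBU then generates the C14 enolate, which closes the oxolane by conjugate addition–elimination at C18 with loss of ethanethiolate (no ene-dione remains at that stage), on the face away from the C12 bridge. The fallback returns to the route at 14. The same base treatment would also rescue any F1 formed as a by-product of the radical reaction.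

Step 8 (proposed new method). The most likely failures are vinylation through oxygen to a seven-membered aryl vinyl ether, intermolecular vinylation at the free ortho positions (which can rearomatise), closure of the other phenolate onto the ethylsulfanyl arm with release of thiolate, and oxidation of the phenolate to the quinone by adventitious air. The fallback uses known chemistry at the cost of material and sets out from 6. Anodic oxidation in methanolic KOH gives the quinone bis-ketal F2, MnO2 gives its bis-enal F3, and mild aqueous acid hydrolyses one ketal to the monoketal F4 (a single isomer by symmetry). About one equivalent of Bu3SnH, added slowly with AIBN in benzene at 80 °C, then abstracts one vinylic bromine per molecule. The vinyl radical of the arm on the β-carbon of the dienone (C7) closes 5-exo to an α-keto radical, matched in polarity, and gives the spiro monoketal F5. The radical of the other arm has only the unactivated α-carbon in reach and is largely lost to reduction. Both bromides are abstracted at similar rates, so at best about half of F4 is used productively. Aqueous oxalic acid unmasks the ene-dione to give the bromo analogue of the precursor, F6. One equivalent of 8 with 2,6-lutidine at −40 °C then exchanges the remaining bromide and returns to the route at 13.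

Step 12. The most likely failures are competing deprotonation at the γ-methylenes C4 and C17 of the enones, an incomplete second hydroxylation, and fragmentation of the α-hydroxy-β-diketone alkoxide (retro-Claisen or α-ketol shift) on warming. The fallback avoids strong base and sets out from 16. Mn(OAc)3·2H2O in benzene at reflux should acetoxylate the α′-positions of both enones through the trivalent manganese enolate and the bridgehead α-keto radical, giving the bis-acetate F7. Methanolysis catalysed by Sc(OTf)3 then returns to the route at 17.

Step 6. The weakness is the statistical distribution: over-substitution to the bis-sulfide and incomplete conversion are inherent to two equivalent, independent sites. The fallback removes the desymmetrisation and sets out from 7. Excess 8 with Et3N gives the bis-sulfide F8, and the conditions of step 7 give the bis-sulfide hydroquinone F10 through the quinone F9 (not isolated). The dearomatisation is then run with thiolate as the leaving group, using i-Pr2NEt and N-ethylmaleimide as an irreversible thiol scavenger, so that thiolate can neither reverse the ring closure nor attack the ene-dione. This returns to the route at 13; it is not precedented and is kept only as a reserve.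

## Further compounds

F1 | step 9 | racemic ring-A-closed diketone with hydrogen at C14 and open ethylsulfanyl enal tether (C14 epimers) | CC1=C2COC[C@]23C(=O)[C@H](C1=O)C(COCC(SCC)=C(C)C=O)C(=O)C3
F2 | step 8 | 1,4-bis{[(2-bromo-4-hydroxy-3-methylbut-2-en-1-yl)oxy]methyl}-3,3,6,6-tetramethoxycyclohexa-1,4-diene | COC1(OC)C=C(COCC(Br)=C(C)CO)C(OC)(OC)C=C1COCC(Br)=C(C)CO
F3 | step 8 | 1,4-bis{[(2-bromo-3-methyl-4-oxobut-2-en-1-yl)oxy]methyl}-3,3,6,6-tetramethoxycyclohexa-1,4-diene | COC1(OC)C=C(COCC(Br)=C(C)C=O)C(OC)(OC)C=C1COCC(Br)=C(C)C=O
F4 | step 8 | 2,5-bis{[(2-bromo-3-methyl-4-oxobut-2-en-1-yl)oxy]methyl}-4,4-dimethoxycyclohexa-2,5-dien-1-one | O=C1C=C(COCC(Br)=C(C)C=O)C(OC)(OC)C=C1COCC(Br)=C(C)C=O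
F5 | step 8 | racemic spiro monoketal (bromo enal arm on C14, dimethyl ketal at C8) | O=C/C(C)=C1/COC[C@@]12CC(=O)C(COCC(Br)=C(C)C=O)=CC2(OC)OC
F6 | step 8 | racemic bromo analogue of 13 | O=C/C(C)=C1/COC[C@]12C(=O)C=C(COCC(Br)=C(C)C=O)C(=O)C2
F7 | step 12 | 10,23-di-O-acetyl target | CC1=C2COC[C@]23C(=O)[C@](OC(C)=O)(C1=O)[C@@]12COCC1=C(C)C(=O)[C@]3(OC(C)=O)C2=O
F8 | step 6 | 4,4'-[(2,5-dimethoxy-1,4-phenylene)bis(methyleneoxy)]bis[3-(ethylsulfanyl)-2-methylbut-2-enal] | O=CC(C)=C(SCC)COCc1cc(OC)c(COCC(SCC)=C(C)C=O)cc1OC
F9 | step 6 | 2,5-bis({[2-(ethylsulfanyl)-3-methyl-4-oxobut-2-en-1-yl]oxy}methyl)cyclohexa-2,5-diene-1,4-dione | O=CC(C)=C(SCC)COCC1=CC(=O)C(COCC(SCC)=C(C)C=O)=CC1=O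
F10 | step 6 | 2,5-bis({[2-(ethylsulfanyl)-3-methyl-4-oxobut-2-en-1-yl]oxy}methyl)benzene-1,4-diol | O=CC(C)=C(SCC)COCc1cc(O)c(COCC(SCC)=C(C)C=O)cc1O
A1 | alternative 1 | cage with benzyloxymethyl groups at C7 and C14, methoxy at C3 and C18, triethylsilyl ethers at C10 and C23 | CC1=C(OC)[C@]3(COCc4ccccc4)C(=O)[C@](O[Si](CC)(CC)CC)(C1=O)[C@@]2(COCc4ccccc4)C(OC)=C(C)C(=O)[C@]3(O[Si](CC)(CC)CC)C2=O
A2 | alternative 1 | the same cage with hydrogen at C7 and C14 | CC1=C(OC)[C@@H]3C(=O)[C@](O[Si](CC)(CC)CC)(C1=O)[C@H]2C(OC)=C(C)C(=O)[C@]3(O[Si](CC)(CC)CC)C2=O
A3 | alternative 1 | benzyl chloromethyl ether | ClCOCc1ccccc1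
A4 | alternative 2 | bis-lactol (hydroxyl at C6 and C15) of the 10,23-dideoxy target | CC1=C2CO[C@H](O)[C@]23C(=O)[C@H](C1=O)[C@@]12[C@H](O)OCC1=C(C)C(=O)[C@@H]3C2=O
A5 | alternative 2 | 2,5-bis(hydroxymethylene)cyclohexane-1,4-dione | O=C1CC(=CO)C(=O)CC1=CO
A6 | alternative 2 | 4-bromo-3-methylfuran-2(5H)-one | CC1=C(Br)COC1=O
A7 | alternative 3 | doubly bridged hexaketone with benzyloxymethyl groups at C7 and C14 (C3 and C18 enols) | CC1=C(O)[C@]3(COCc4ccccc4)C(=O)[C@H](C1=O)[C@@]2(COCc4ccccc4)C(O)=C(C)C(=O)[C@@H]3C2=O
A8 | alternative 3 | 1,4-dimethoxy-2,5-bis[(benzyloxy)methyl]cyclohexa-1,4-diene | COC1=C(COCc2ccccc2)CC(OC)=C(COCc2ccccc2)C1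
A9 | alternative 3 | methylmalonyl dichloride | CC(C(=O)Cl)C(=O)Cl
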